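The number I began from was 9.67 × 10⁻⁴ min⁻¹: k2 times the solubility to the power 1.5, the first-order rate constant of starting material in south when c(coupling partner) stands at its solubility.

    starting material + target ⇌ idle adduct, settled at all times (K1 = 71 M⁻¹, ΔH1 = 13.0 kJ mol⁻¹)
    starting material + coupling partner → target, rate k2*[starting material]*[coupling partner]^1.5 (k2 = 0.169 M⁻¹·⁵ min⁻¹, Ea2 = 51.0 kJ mol⁻¹)
    solid reagent ⇌ coupling partner, rate k3*(cs3 - [coupling partner]) while solid is left; crystals form when [coupling partner] > cs3 (cs3 = 32 mM, k3 = 0.0199 min⁻¹)
    (constants at −20 °C)

| flask | starting material | solid reagent | temperature | time |
|---|---|---|---|---|
| south | 0.10 M | 2.00 equiv | −20 °C | 1.0 h |
| north | 0.10 M | 2.00 equiv | −12 °C | 1.0 h |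

- in percentages every species weighs as the starting material in it: one idle adduct counts as two
- for target the idle adduct is counted in
- as a solid, counted per litre of solution: solid reagent
- the constants hold at −20 °C; other temperatures follow from the activation energies and enthalpies
- at the start none of the solid reagent is in solution
- in an amount of target, one idle adduct counts as one target

- which of these there is most of at the end, counted by the starting material in it, south (target / starting material)
- which of these there is most of at the end, counted by the starting material in it, north (target / starting material)
- final amount of the leader among these, as a percentage of the starting material charged, in south
- final amount of the leader among these, as a percentage of the starting material charged, in north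

I took this constant as the ceiling for south; it corresponds to a half-life of 11.9 h. The real rate began at nothing, though: at the start none of the solid reagent was in solution. With c(coupling partner) treated as a set curve, cs3·(1 − exp(−k3·t)), starting material falls in a pseudo-first-order way, and the lag is one factor on the rate. In south that factor, the curve's fraction of solubility raised to the power 1.5, was:

halfway: 0.301; at the end: 0.582

mean over the run, by Simpson's rule: 0.298

The other slowings I set to one. Partner drawn by the coupling, by this estimate about 1.73 mM, was less than the curve's 22.3 mM at the end. In powers of ten, the ceiling over the hour and the lag add:

log10 of ceiling × time: −1.24; log10 of mean lag: −0.526; sum: −1.76

So the reach, the ceiling constant times the time times the mean lag, which is my estimate of the share of starting material coupled, came to 1.73% in south.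

A target bound in the idle adduct ties up one further starting material, and at the start's concentration the bound share of target reckons to 87.7%. That put free starting material in south at 96.8% by my estimate, more than the target. I stopped at south.

The forecast named starting material in south and starting material in north, at 97.1% and 94.2%; its south figure stands above mine. Its ground: “Dissolution is the bottleneck”.

South ended with 97.0% starting material and north with 94.1%, starting material leading in both, while target in south stood at 1.60% against my reach of 1.73%. At the end of south, the half-life by the coupling path was 22 h, longer than the run of 1.0 h. For south left until 2.5 h, the same lines give a mean lag of 0.609 and a reach of 8.84%, and that flask held 7.23% target, all its forms counted.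

The constants used here were drawn at random within sensible limits; the result is computed.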